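## Analysis of the target

Target 21 is a γ-butyrolactone, numbered O1, C2(=O), C3, C4, C5. C3 is fully substituted and carries a tertiary hydroxyl and the (4-hydroxy-3-methoxyphenyl)methyl group of ring A. C4 carries a secondary benzylic carbinol, C7', bound to ring B (again 4-hydroxy-3-methoxyphenyl), and C5 is an unsubstituted CH2. The three contiguous stereocenters are C3 (S), C4 (R) and C7' (R). On the lactone the C4 side chain is trans to the ring A benzyl group and cis to the C3 hydroxyl, and C7' must be set relative to C4 outside any ring. The C7' hydroxyl is the most sensitive site: it is para-hydroxybenzylic (quinone methide formation, epimerisation, acid-induced cyclisation onto ring A) and γ to the lactone carbonyl (acyl migration under base). The two phenols and the tertiary α-hydroxy lactone add to this. The main difficulty is the oxygenated quaternary C3 in the absolute sense, with two further centers to be related to it. The strategy rests on two features. C5 is a lone CH2 between O1 and C4, that is, one formaldehyde carbon. C3 with its hydroxyl, the carboxyl carbon C2 and the CH2 that becomes C4 is the skeleton of (S)-malic acid 7, with the ring A benzyl group in place of the malic hydrogen. With C7' at the ketone level, C4 is an enolisable methylene, so C4–C5 is an aldol bond and O1–C2 an ester exchange.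

## Retrosynthetic reasoning

**21 to 20.** The last operation only frees the two phenols. Both are carried as triisopropylsilyl ethers, which tolerate organolithium and organozinc reagents, amidine base, anhydrous acid and hydride, and which leave under buffered fluoride. These are the only conditions the C7' carbinol is expected to tolerate. Hydrogenolysis of benzyl ethers would endanger the C7'–O bond, and acid-labile acetals would invite ionisation at C7'.

**20 to 19.** The C7'–H bond is cut, taking the carbinol back to aryl ketone 19. This removes one stereocenter, keeps the acyl-migration and quinone methide problems out of all earlier steps, and makes C4–H acidic. The forward step must deliver hydride to one carbonyl face. The C3 hydroxyl and the aroyl group are cis on the lactone and can be bridged by a divalent metal; in that chelate the two faces differ by C4–H against C5.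

**19 to 16 and 17.** The C4–C5 and O1–C2 bonds are cut. C5 has no substituent and no stereocenter, so it is formaldehyde 17, whose carbon is the electrophile for C4 and whose oxygen is the nucleophile for C2. What remains is acyclic keto ester 16 with C3 as its only stereocenter. Cutting C3–C4 instead would mean an aldol of a ketone enolate onto an α-keto ester, creating the quaternary center without control. Cutting the C3–benzyl bond at the lactone stage would require an enolate at C3 in a compound whose acidic site is C4. The forward step needs enolisation at the only available α-CH2, a single hydroxymethylation, ring closure onto the ester, and equilibration of C4 against C3.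

**16 to 15.** The methyl ester and the tertiary hydroxyl of 16 are released together by acid methanolysis of dioxolanone 15. This acetal of pivalaldehyde 8 masks both functions during the C–C bond formations and carries the stereochemical information.

**15 to 12 and 6.** The bond between ring B and the ketone carbon is cut. The acyl partner is acid chloride 12; the aryl partner is arylzinc chloride 14, made from aryl bromide 6 through aryllithium 13, and the two are joined under palladium catalysis. An amide-type acyl donor would need a hard nucleophile such as 13, which would also attack the activated dioxolanone carbonyl; the organozinc does not. Electrophilic acylation of the arene is ruled out because it would enter para to the methoxy group. Bromide 6 fixes the position and comes from phenol 5 by silylation.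

**12 to 11 to 9 and 4.** Acid chloride 12 comes from acid 11. In 11 the C3–CH2(ring A) bond is cut: dianion 10 of dioxolanone acid 9 is alkylated by benzyl bromide 4 on the face away from the tert-butyl group, so the benzyl group replaces the former hydrogen with retention. This buys the quaternary center in the absolute sense from the chiral pool. Bromide 4 comes from vanillin 1 through silyl ether 2 and alcohol 3.

**9 to 7 and 8.** Acetalisation of the α-hydroxy acid unit of 7 with 8 gives the cis dioxolanone 9.

## Alternatives that were turned down

**Alternative 1:** Conjunctive cross-coupling at C3.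
- Disconnection: the bond from ring A to its benzylic CH2 and the C3–C2 bond are cut together. C3 and the benzylic carbon become the alkene carbons of alkenyl pinacol boronate A2, which already holds C4, C5 (as a silylated CH2OH) and the protected C7' carbinol.
- Forward key step: (methoxymethoxy)methyllithium A3 adds to boron. The arylpalladium species from ring A aryl triflate A4 and zerovalent palladium (from Pd(OAc)2 and a chiral ferrocene bisphosphine) activates the alkene. The CH2OMOM group shifts from boron to C3 and reductive elimination joins the terminal carbon to ring A, giving tertiary boronate A1.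
- For it: three fragments meet in one catalytic step, and C3 is set by the ligand.
- Against it: C2 arrives as a protected CH2OH and needs unmasking and two oxidations beside a free tertiary alcohol and two electron-rich arenes. The α-alkoxymethyllithium is fragile. Tertiary boronates from α-branched alkenyl boronates are the demanding end of this reaction, and here the α-substituent carries two stereocenters that may oppose the catalyst. A2 needs its own asymmetric synthesis of the C4/C7' pair.
- Comparison: this route is stronger in convergence and catalyst control at C3. The chosen route offers instead a C3 taken from 7 through a crystalline relay, a C2 at the carboxyl level from the start, and a key step that closes the ring.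

**Alternative 2:** Sharpless epoxidation of an acyclic allylic alcohol.
- Disconnection: the C3–O bond is cut. C3 and the ring A benzylic carbon are the alkene carbons of (E)-allylic alcohol A6, whose CH2OH is the future C2.
- Forward key step: Ti(OiPr)4, L-(+)-diisopropyl tartrate and tBuOOH deliver oxygen to one alkene face and give epoxy alcohol A5. The benzylic C–O bond of the oxirane is later cleaved reductively, and the CH2OH is oxidised and lactonised.
- For it: the facial sense is reagent-controlled and highly predictable.
- Against it: the oxirane carbon on ring A is a para-oxygenated benzylic position that ionises under the Lewis acidic titanium conditions. A6 is a 2,3-disubstituted allylic alcohol with a branched, stereogenic substituent, so it should react slowly and may be mismatched. A geometrically pure trisubstituted alkene is required. The reductive opening must spare the C7' benzylic C–O bond, and C2 again enters at the alcohol level.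
- Comparison: it equals the chosen route in predictability of the absolute sense at C3. It is weaker in product stability and in the number of operations after the key step.

**Alternative 3:** Benzyl 1,2-shift lactonisation.
- Disconnection: the O1–C2 and C3–CH2(ring A) bonds are cut. The precursor is hydroxy 1,2-diketone A8, in which the future C2 carries the benzyl group and C3 is a ketone.
- Forward key step: the C5 hydroxyl adds to the benzyl-bearing ketone to give a five-membered hemiketal. A ketol-type shift moves the benzyl group to the neighbouring carbonyl carbon while the hemiketal collapses to the lactone, giving A7, the tris-silyl ether of the target.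
- For it: the quaternary center, the tertiary alcohol and the lactone appear in one redox-neutral step, and only desilylation follows. That is one step fewer after the key step than in the chosen route.
- Against it: the face of C3 that receives the benzyl group is controlled only by C4 through a reversible hemiketal. A8 has an enolisable benzylic CH2 (it should sit largely as the enol), an epimerisable C4–H and a β-silyloxy group at C7' open to elimination. A ketol shift of an unactivated benzyl group that ends in a lactone lacks close precedent.
- Comparison: it is stronger in endgame economy. The chosen route offers a C3 whose configuration is bought, not induced, and a key step made only of ordinary elementary events.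

Key step: step 10

Assumption: formaldehyde 17 is charged as paraformaldehyde, which the amidine base depolymerises to the monomer in the flask.

## Route

Step 1
Reactants: 1 vanillin
Product: 2 3-methoxy-4-(triisopropylsilyloxy)benzaldehyde
Conditions: TIPSCl, imidazole, DMF, rt
Reagents that add atoms: triisopropylsilyl chloride (TIPSCl), CC(C)[Si](Cl)(C(C)C)C(C)C
Why: Imidazole-promoted silylation of the phenol; the aldehyde is inert and the bulky aryl silyl ether should last until the final fluoride step.

Step 2
Reactants: 2 3-methoxy-4-(triisopropylsilyloxy)benzaldehyde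
Product: 3 [3-methoxy-4-(triisopropylsilyloxy)phenyl]methanol
Conditions: NaBH4, THF/MeOH, 0 °C
Reagents that add atoms: none
Why: Borohydride reduction of an aromatic aldehyde to the benzylic alcohol; a short reaction at 0 °C should leave the aryl silyl ether intact.

Step 3
Reactants: 3 [3-methoxy-4-(triisopropylsilyloxy)phenyl]methanol
Product: 4 [4-(bromomethyl)-2-methoxyphenoxy]triisopropylsilane (ring A benzyl bromide)
Conditions: PBr3, Et2O, 0 °C
Reagents that add atoms: phosphorus tribromide (PBr3), BrP(Br)Br
Why: Bromination of the benzylic alcohol through its phosphite ester with displacement by bromide; the electron-rich bromide ionises easily and is used at once without chromatography.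

Step 4
Reactants: 5 4-bromo-2-methoxyphenol
Product: 6 (4-bromo-2-methoxyphenoxy)triisopropylsilane (ring B aryl bromide)
Conditions: TIPSCl, imidazole, DMF, rt
Reagents that add atoms: triisopropylsilyl chloride (TIPSCl), CC(C)[Si](Cl)(C(C)C)C(C)C
Why: Phenol silylation as in step 1; the bromine para to the silyloxy group fixes the position of the later aryl–carbonyl bond.

Step 5
Reactants: 7 (S)-malic acid, 8 pivalaldehyde
Product: 9 [(2S,4S)-2-tert-butyl-5-oxo-1,3-dioxolan-4-yl]acetic acid (cis)
Conditions: p-TsOH·H2O (cat.), H2SO4 (cat.), pentane, reflux, Dean–Stark; recrystallisation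
Reagents that add atoms: none
Why: Acid-catalysed acetalisation of the α-hydroxy acid unit with azeotropic removal of water closes the five-membered dioxolanone and leaves the β-carboxyl free; the new acetal center equilibrates under acid, and the cis isomer (tert-butyl and CH2CO2H on the same face) is favoured and purified by crystallisation.

Step 6
Reactants: 9 [(2S,4S)-2-tert-butyl-5-oxo-1,3-dioxolan-4-yl]acetic acid, 4 [4-(bromomethyl)-2-methoxyphenoxy]triisopropylsilane
Product: 11 [(2S,4S)-2-tert-butyl-4-[3-methoxy-4-(triisopropylsilyloxy)benzyl]-5-oxo-1,3-dioxolan-4-yl]acetic acid, via dilithium dianion 10 (not isolated)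
Conditions: LiN(SiMe3)2 (2.2 equiv), THF, −78 °C; then 4, −78 °C; 1 M HCl
Reagents that add atoms: none
Why: Enolate alkylation with self-regeneration of the stereocenter: the trigonal carbon of carboxylate–enolate 10 is shielded on one face by the tert-butyl group, so the benzyl bromide enters trans to it and replaces the former hydrogen with retention, setting the future C3 as S; the mixture is kept at −78 °C because the enolate fragments on warming.

Step 7
Reactants: 11 [(2S,4S)-2-tert-butyl-4-[3-methoxy-4-(triisopropylsilyloxy)benzyl]-5-oxo-1,3-dioxolan-4-yl]acetic acid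
Product: 12 [(2S,4S)-2-tert-butyl-4-[3-methoxy-4-(triisopropylsilyloxy)benzyl]-5-oxo-1,3-dioxolan-4-yl]acetyl chloride
Conditions: (COCl)2, DMF (cat.), CH2Cl2, 0 °C to rt; evaporate
Reagents that add atoms: oxalyl chloride, O=C(Cl)C(=O)Cl
Why: Acid chloride formation under Vilsmeier-type catalysis; the dioxolanone (itself made under strong acid) and the aryl silyl ether should tolerate the anhydrous HCl, and the crude chloride is used directly.

Step 8
Reactants: 12 [(2S,4S)-2-tert-butyl-4-[3-methoxy-4-(triisopropylsilyloxy)benzyl]-5-oxo-1,3-dioxolan-4-yl]acetyl chloride, 6 (4-bromo-2-methoxyphenoxy)triisopropylsilane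
Product: 15 (2S,5S)-2-tert-butyl-5-[3-methoxy-4-(triisopropylsilyloxy)benzyl]-5-{2-[3-methoxy-4-(triisopropylsilyloxy)phenyl]-2-oxoethyl}-1,3-dioxolan-4-one, via aryllithium 13 (not isolated), via arylzinc chloride 14 (not isolated)
Conditions: 6, n-BuLi, THF, −78 °C; ZnCl2, −78 to 0 °C; then 12, Pd(PPh3)4 (3 mol%), THF, 0 °C to rt
Reagents that add atoms: none
Why: Negishi acylation: bromine–lithium exchange and transmetalation to zinc give 14, zerovalent palladium inserts into the C–Cl bond of 12, and aryl transfer followed by reductive elimination gives the ketone; the arylzinc is too soft to add to the dioxolanone carbonyl or to the product ketone, which an aryllithium would attack.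

Step 9
Reactants: 15 (2S,5S)-2-tert-butyl-5-[3-methoxy-4-(triisopropylsilyloxy)benzyl]-5-{2-[3-methoxy-4-(triisopropylsilyloxy)phenyl]-2-oxoethyl}-1,3-dioxolan-4-one
Product: 16 methyl (2S)-2-hydroxy-2-[3-methoxy-4-(triisopropylsilyloxy)benzyl]-4-[3-methoxy-4-(triisopropylsilyloxy)phenyl]-4-oxobutanoate
Conditions: HCl (from AcCl), MeOH, 0 °C to rt
Reagents that add atoms: methanol, CO
Why: Acid-catalysed methanolysis of the acylal-type dioxolanone (transesterification with loss of the aldehyde) releases the methyl ester and the tertiary hydroxyl without breaking any bond at the quaternary carbon; acid is used because methoxide would attack the aryl silyl ethers and promote retro-aldol cleavage of the β-hydroxy ketone.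

Step 10
Reactants: 16 methyl (2S)-2-hydroxy-2-[3-methoxy-4-(triisopropylsilyloxy)benzyl]-4-[3-methoxy-4-(triisopropylsilyloxy)phenyl]-4-oxobutanoate, 17 formaldehyde
Product: 19 (3S,4S)-3-hydroxy-3-[3-methoxy-4-(triisopropylsilyloxy)benzyl]-4-[3-methoxy-4-(triisopropylsilyloxy)benzoyl]oxolan-2-one, via hydroxymethyl ketone 18 (not isolated)
Conditions: (CH2O)n (1.3 equiv), DBU (0.2 equiv), THF, 0 °C to rt; AcOH
Reagents that add atoms: none
Why: The amidine reversibly deprotonates the only enolisable position of 16, the CH2 between the ketone and the quaternary carbinol (the ester has no α-hydrogen), and the enolate adds to monomeric formaldehyde in a crossed aldol reaction to give 18 and form C4–C5. The primary oxygen of 18 then attacks the methyl ester in a 5-exo-trig acyl substitution, helped by the fully substituted C3, which expels methanol, forms O1–C2, closes the γ-lactone and makes the hydroxymethylation irreversible. The closest known reaction type is the base-mediated hydroxymethylation of 3-aroylpropionic acid derivatives with formaldehyde followed by γ-lactonisation to 4-aroylbutyrolactones. The new center C4 is not fixed in the C–C bond formation but by equilibration through the ketone enolate under the same base, controlled by the quaternary C3: the aroyl group should settle trans to the larger ring A benzyl group and cis to the hydroxyl, from which it can accept a hydrogen bond. The step needs single over double hydroxymethylation; after ring closure the remaining C4–H sits on a tertiary carbon beside a quaternary one, a second adduct can revert, and formaldehyde is limited to a small excess. Ring-opening β-elimination of the lactone oxygen is the reverse of a 5-endo-trig closure and is stereoelectronically slow. Dehydration across C3–C4 and retro-aldol cleavage at C3 are held back by substoichiometric base, which leaves the tertiary hydroxyl protonated, by low temperature and by the acetic acid quench. No bond to C3 changes, so the configuration from malic acid is carried through.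

Step 11
Reactants: 19 (3S,4S)-3-hydroxy-3-[3-methoxy-4-(triisopropylsilyloxy)benzyl]-4-[3-methoxy-4-(triisopropylsilyloxy)benzoyl]oxolan-2-one
Product: 20 (3S,4R)-3-hydroxy-4-{(R)-hydroxy[3-methoxy-4-(triisopropylsilyloxy)phenyl]methyl}-3-[3-methoxy-4-(triisopropylsilyloxy)benzyl]oxolan-2-one
Conditions: Zn(BH4)2, Et2O, −30 to 0 °C; sat. NH4Cl
Reagents that add atoms: none
Why: Chelation-controlled reduction (cyclic Cram model): divalent zinc bridges the C3 alkoxide and the ketone oxygen, which are cis on the lactone, in a six-membered chelate; with the carbonyl oxygen held syn to C3 the two faces are flanked by C4–H and by C5, and hydride enters past C4–H on the convex face of the bicyclic chelate, which gives the (R)-carbinol; lactone and silyl ethers should be inert at this temperature.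

Step 12
Reactants: 20 (3S,4R)-3-hydroxy-4-{(R)-hydroxy[3-methoxy-4-(triisopropylsilyloxy)phenyl]methyl}-3-[3-methoxy-4-(triisopropylsilyloxy)benzyl]oxolan-2-one
Product: 21 (3S,4R)-3-hydroxy-4-[(R)-hydroxy(4-hydroxy-3-methoxyphenyl)methyl]-3-(4-hydroxy-3-methoxybenzyl)oxolan-2-one (CNP0352022.1)
Conditions: Bu4NF, AcOH (1:1), THF, 0 °C
Reagents that add atoms: none
Why: Fluoride cleaves both aryl Si–O bonds; acetic acid protonates each phenoxide as it forms, so neither acyl migration to the C7' oxygen nor quinone methide formation at C7' should be triggered.

## Compound list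

1 | vanillin | COc1cc(C=O)ccc1O | starting material
2 | 3-methoxy-4-(triisopropylsilyloxy)benzaldehyde | COc1cc(C=O)ccc1O[Si](C(C)C)(C(C)C)C(C)C | intermediate
3 | [3-methoxy-4-(triisopropylsilyloxy)phenyl]methanol | COc1cc(CO)ccc1O[Si](C(C)C)(C(C)C)C(C)C | intermediate
4 | [4-(bromomethyl)-2-methoxyphenoxy]triisopropylsilane | COc1cc(CBr)ccc1O[Si](C(C)C)(C(C)C)C(C)C | intermediate
5 | 4-bromo-2-methoxyphenol | COc1cc(Br)ccc1O | starting material
6 | (4-bromo-2-methoxyphenoxy)triisopropylsilane | COc1cc(Br)ccc1O[Si](C(C)C)(C(C)C)C(C)C | intermediate
7 | (S)-malic acid | O[C@@H](CC(=O)O)C(=O)O | starting material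
8 | pivalaldehyde | CC(C)(C)C=O | starting material
9 | [(2S,4S)-2-tert-butyl-5-oxo-1,3-dioxolan-4-yl]acetic acid | CC(C)(C)[C@H]1O[C@@H](CC(=O)O)C(=O)O1 | intermediate
10 | dilithium enolate–carboxylate of 9 | CC(C)(C)[C@H]1OC(CC(=O)[O-])=C([O-])O1.[Li+].[Li+] | intermediate
11 | [(2S,4S)-2-tert-butyl-4-[3-methoxy-4-(triisopropylsilyloxy)benzyl]-5-oxo-1,3-dioxolan-4-yl]acetic acid | CC(C)(C)[C@H]1O[C@](CC(=O)O)(Cc2ccc(O[Si](C(C)C)(C(C)C)C(C)C)c(OC)c2)C(=O)O1 | intermediate
12 | [(2S,4S)-2-tert-butyl-4-[3-methoxy-4-(triisopropylsilyloxy)benzyl]-5-oxo-1,3-dioxolan-4-yl]acetyl chloride | CC(C)(C)[C@H]1O[C@](CC(=O)Cl)(Cc2ccc(O[Si](C(C)C)(C(C)C)C(C)C)c(OC)c2)C(=O)O1 | intermediate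
13 | [3-methoxy-4-(triisopropylsilyloxy)phenyl]lithium | COc1cc([Li])ccc1O[Si](C(C)C)(C(C)C)C(C)C | intermediate
14 | [3-methoxy-4-(triisopropylsilyloxy)phenyl]zinc chloride | COc1cc([Zn]Cl)ccc1O[Si](C(C)C)(C(C)C)C(C)C | intermediate
15 | (2S,5S)-2-tert-butyl-5-[3-methoxy-4-(triisopropylsilyloxy)benzyl]-5-{2-[3-methoxy-4-(triisopropylsilyloxy)phenyl]-2-oxoethyl}-1,3-dioxolan-4-one | CC(C)(C)[C@H]1O[C@](CC(=O)c2ccc(O[Si](C(C)C)(C(C)C)C(C)C)c(OC)c2)(Cc2ccc(O[Si](C(C)C)(C(C)C)C(C)C)c(OC)c2)C(=O)O1 | intermediate
16 | methyl (2S)-2-hydroxy-2-[3-methoxy-4-(triisopropylsilyloxy)benzyl]-4-[3-methoxy-4-(triisopropylsilyloxy)phenyl]-4-oxobutanoate | COc1cc(C[C@@](O)(C(=O)OC)CC(=O)c2ccc(O[Si](C(C)C)(C(C)C)C(C)C)c(OC)c2)ccc1O[Si](C(C)C)(C(C)C)C(C)C | intermediate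
17 | formaldehyde | C=O | starting material
18 | methyl (2S)-2-hydroxy-3-(hydroxymethyl)-2-[3-methoxy-4-(triisopropylsilyloxy)benzyl]-4-[3-methoxy-4-(triisopropylsilyloxy)phenyl]-4-oxobutanoate (both epimers at the hydroxymethyl-bearing carbon) | COc1cc(C[C@@](O)(C(=O)OC)C(CO)C(=O)c2ccc(O[Si](C(C)C)(C(C)C)C(C)C)c(OC)c2)ccc1O[Si](C(C)C)(C(C)C)C(C)C | intermediate
19 | (3S,4S)-3-hydroxy-3-[3-methoxy-4-(triisopropylsilyloxy)benzyl]-4-[3-methoxy-4-(triisopropylsilyloxy)benzoyl]oxolan-2-one | COc1cc(C[C@@]2(O)C(=O)OC[C@@H]2C(=O)c2ccc(O[Si](C(C)C)(C(C)C)C(C)C)c(OC)c2)ccc1O[Si](C(C)C)(C(C)C)C(C)C | intermediate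
20 | (3S,4R)-3-hydroxy-4-{(R)-hydroxy[3-methoxy-4-(triisopropylsilyloxy)phenyl]methyl}-3-[3-methoxy-4-(triisopropylsilyloxy)benzyl]oxolan-2-one | COc1cc(C[C@@]2(O)C(=O)OC[C@@H]2[C@@H](O)c2ccc(O[Si](C(C)C)(C(C)C)C(C)C)c(OC)c2)ccc1O[Si](C(C)C)(C(C)C)C(C)C | intermediate
21 | (3S,4R)-3-hydroxy-4-[(R)-hydroxy(4-hydroxy-3-methoxyphenyl)methyl]-3-(4-hydroxy-3-methoxybenzyl)oxolan-2-one | COc1cc(C[C@@]2(O)C(=O)OC[C@@H]2[C@@H](O)c2ccc(O)c(OC)c2)ccc1O | target

## Step count and least certain steps

Total step count: 12. Longest linear sequence: 10 steps (1, 2, 3, 4, 11, 12, 15, 16, 19, 20, 21); from 7 it is 8 steps.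

**Step 10 (key step).**
- Risks: loss of configuration at C3 by retro-aldol cleavage and re-closure of the tertiary β-hydroxy ketone once its hydroxyl is deprotonated; base-induced dehydration across C3–C4 toward the conjugated butenolide; a second hydroxymethylation at C4; incomplete equilibration at C4.
- Fallback: it sets out from 16 and returns at 19. TMSOTf and Et3N in CH2Cl2 at 0 °C convert the ketone to its silyl enol ether and cap the tertiary hydroxyl, giving the bis(trimethylsilyl) enol ether F1. A Mukaiyama-type hydroxymethylation with aqueous 17 and Sc(OTf)3 (cat.) in THF then forms the C4–C5 bond without any enolate or alkoxide. Dilute HCl work-up removes the tertiary silyl ether and closes the lactone through 18. If both C4 epimers are present, a brief treatment with catalytic amine base should bring them to 19.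

**Step 11.**
- Risks: poor facial selectivity if the zinc chelate does not form fully (the open-chain Felkin–Anh mode leads to the C7' epimer), or if the ring A benzyl group, which lies on the convex face 1,3 to the carbonyl carbon, hinders hydride approach; hydride attack on the α-hydroxy lactone; acyl migration to the new alkoxide.
- Fallback: it sets out from 19 and returns at 20 and replaces substrate control by reagent control. A Corey–Bakshi–Shibata reduction with 2-methyl-CBS-oxazaborolidine (the enantiomer that delivers the (R)-carbinol) and excess BH3·SMe2 in THF at −20 °C is used; the tertiary hydroxyl consumes one hydride. On the acetophenone model, with the aryl group as the large substituent, the catalyst enantiomer should decide the configuration at C7'. This fallback makes no new compound (F0).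

**Step 6.**
- Risks: fragmentation of the dianion if the temperature rises; ionisation and self-condensation of the electron-rich bromide 4; incomplete alkylation.
- Fallback: it sets out from 9 (through 10) and aldehyde 2 and returns at 11. Aldol addition of 10 to 2 at −78 °C, with the same facial sense anti to the tert-butyl group, gives the benzylic hydroxy acid F2 as a mixture of carbinol epimers. Ionic deoxygenation with Et3SiH and TFA in CH2Cl2 at 0 °C then removes the benzylic oxygen, which the electron-rich ring A activates.

**Step 8.**
- Risks: intramolecular Friedel–Crafts acylation of ring A by the acid chloride (six-membered ring, para to the methoxy group) under the Lewis acidic zinc salts; slow transmetalation.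
- Fallback: it sets out from 11 and returns at 15. Steglich-type thioesterification with ethanethiol (EDC·HCl, DMAP, CH2Cl2) gives the S-ethyl thioester F3, an acyl donor that cannot acylate the arene. Fukuyama coupling of F3 with 14 and PdCl2(PPh3)2 in THF/toluene gives the ketone.

**Step 9.**
- Risks: acid-promoted dehydration of the β-hydroxy ketone; slow acyl substitution at the hindered carbonyl; partial loss of an aryl silyl ether on prolonged exposure.
- Fallback: it sets out from 15 and returns at 16. Aqueous acid hydrolysis (TFA, H2O, THF, rt) cleaves the acetal to the hydroxy acid F4. This is esterified by O-alkylation with TMSCHN2 in toluene/MeOH, which avoids acyl substitution at the hindered carbon.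

**Step 12.**
- Risks: acyl migration of the lactone to the C7' oxygen; loss of configuration at C7' through quinone methide formation once the ring B phenoxide is free.
- Fallback: it sets out from 19 and returns at 21 by reversing the last two operations. Desilylation of 19 with Bu4NF/AcOH gives the bisphenol keto lactone F5, which has no C7' hydroxyl to migrate or ionise. Chelation-controlled reduction with excess Zn(BH4)2 in THF/Et2O, with a mildly acidic work-up, then completes the route.

## Further compounds

F1 | step 10 | methyl (2S,3Z)-2-[3-methoxy-4-(triisopropylsilyloxy)benzyl]-4-[3-methoxy-4-(triisopropylsilyloxy)phenyl]-2,4-bis(trimethylsilyloxy)but-3-enoate | COc1cc(C[C@@](O[Si](C)(C)C)(C(=O)OC)/C=C(\O[Si](C)(C)C)c2ccc(O[Si](C(C)C)(C(C)C)C(C)C)c(OC)c2)ccc1O[Si](C(C)C)(C(C)C)C(C)C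
F0 | step 11 | none | none
F2 | step 6 | [(2S,4R)-2-tert-butyl-4-{hydroxy[3-methoxy-4-(triisopropylsilyloxy)phenyl]methyl}-5-oxo-1,3-dioxolan-4-yl]acetic acid (carbinol epimers) | CC(C)(C)[C@H]1O[C@](CC(=O)O)(C(O)c2ccc(O[Si](C(C)C)(C(C)C)C(C)C)c(OC)c2)C(=O)O1
F3 | step 8 | S-ethyl [(2S,4S)-2-tert-butyl-4-[3-methoxy-4-(triisopropylsilyloxy)benzyl]-5-oxo-1,3-dioxolan-4-yl]ethanethioate | CC(C)(C)[C@H]1O[C@](CC(=O)SCC)(Cc2ccc(O[Si](C(C)C)(C(C)C)C(C)C)c(OC)c2)C(=O)O1
F4 | step 9 | (2S)-2-hydroxy-2-[3-methoxy-4-(triisopropylsilyloxy)benzyl]-4-[3-methoxy-4-(triisopropylsilyloxy)phenyl]-4-oxobutanoic acid | COc1cc(C[C@@](O)(C(=O)O)CC(=O)c2ccc(O[Si](C(C)C)(C(C)C)C(C)C)c(OC)c2)ccc1O[Si](C(C)C)(C(C)C)C(C)C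
F5 | step 12 | (3S,4S)-3-hydroxy-3-(4-hydroxy-3-methoxybenzyl)-4-(4-hydroxy-3-methoxybenzoyl)oxolan-2-one | COc1cc(C[C@@]2(O)C(=O)OC[C@@H]2C(=O)c2ccc(O)c(OC)c2)ccc1O
A1 | alternative 1 | tertiary pinacol boronate at C3 carrying the ring A benzyl group and CH2OMOM | COc1cc(C[C@@](B2OC(C)(C)C(C)(C)O2)(COCOC)[C@H](CO[Si](CC)(CC)CC)[C@@H](O[Si](C)(C)C(C)(C)C)c2ccc(O[Si](C(C)C)(C(C)C)C(C)C)c(OC)c2)ccc1O[Si](C(C)C)(C(C)C)C(C)C
A2 | alternative 1 | 1,1-disubstituted alkenyl pinacol boronate holding C4, C5 and C7' | C=C(B1OC(C)(C)C(C)(C)O1)[C@H](CO[Si](CC)(CC)CC)[C@@H](O[Si](C)(C)C(C)(C)C)c1ccc(O[Si](C(C)C)(C(C)C)C(C)C)c(OC)c1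
A3 | alternative 1 | (methoxymethoxy)methyllithium | [Li]COCOC
A4 | alternative 1 | 3-methoxy-4-(triisopropylsilyloxy)phenyl trifluoromethanesulfonate | COc1cc(OS(=O)(=O)C(F)(F)F)ccc1O[Si](C(C)C)(C(C)C)C(C)C
A5 | alternative 2 | trisubstituted 2,3-epoxy alcohol with C3 configured as in the target | OC[C@@]1(O[C@H]1c2ccc(O[Si](C(C)C)(C(C)C)C(C)C)c(OC)c2)[C@H](CO[Si](CC)(CC)CC)[C@@H](O[Si](C)(C)C(C)(C)C)c1ccc(O[Si](C(C)C)(C(C)C)C(C)C)c(OC)c1
A6 | alternative 2 | (E)-3-(ring A)-2-substituted allylic alcohol | OC/C(=C/c1ccc(O[Si](C(C)C)(C(C)C)C(C)C)c(OC)c1)[C@H](CO[Si](CC)(CC)CC)[C@@H](O[Si](C)(C)C(C)(C)C)c1ccc(O[Si](C(C)C)(C(C)C)C(C)C)c(OC)c1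
A7 | alternative 3 | target as its tris-silyl ether (carbinol TBS, phenols TIPS) | COc1cc(C[C@@]2(O)C(=O)OC[C@@H]2[C@@H](O[Si](C)(C)C(C)(C)C)c2ccc(O[Si](C(C)C)(C(C)C)C(C)C)c(OC)c2)ccc1O[Si](C(C)C)(C(C)C)C(C)C
A8 | alternative 3 | hydroxy 1,2-diketone with the ring A benzyl group on the distal ketone | OC[C@H]([C@@H](O[Si](C)(C)C(C)(C)C)c1ccc(O[Si](C(C)C)(C(C)C)C(C)C)c(OC)c1)C(=O)C(=O)Cc1ccc(O[Si](C(C)C)(C(C)C)C(C)C)c(OC)c1
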